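Ring A is split into two three-carbon pieces across C2–C3 and C5–C6. Its C3–C4–C5 segment (prenyl, OH, prenyl) is locally symmetric and corresponds to 1,3-diprenylacetone. C6(OMe)–C1(acyl)–C2(OH) corresponds to a malonate-derived ketene dimethyl acetal that already carries the single O-methyl group. In one flask the ketone enolate replaces one acetal methoxy group (C5–C6) and the α′-carbanion of the adduct acylates a malonate ester (C2–C3); tautomerisation gives the hexasubstituted benzoate. No regiochemical choice arises, since both sides of the ketone and both esters are equivalent. The ester left on C1 is finally converted into the phenyl ketone with phenyllithium.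

Key step: step 5

Remark: the mono- and bis-prenylated keto diesters of step 1 and the in-flask adduct of step 5 carry stereocentres that form without control and are erased in the next bond reorganisation, so their SMILES carry no configuration; the target has no stereocentre.

Step 1
Reactants: 1 dimethyl 3-oxopentanedioate; 2 prenyl bromide (1-bromo-3-methylbut-2-ene)
Product: 4 dimethyl 2,4-bis(3-methylbut-2-enyl)-3-oxopentanedioate, via mono-prenylated keto diester 3 (not isolated)
Conditions: NaH (1.05 equiv), THF, 0 °C, then 2 (1.05 equiv), rt; second identical NaH/2 cycle in the same flask; aq NH4Cl
Reagents that add atoms: prenyl bromide (second equivalent), CC(C)=CCBr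
Why: Two successive SN2 C-alkylations of a β-keto ester enolate with a primary allylic bromide, in which the untouched CH2 of the mono-prenylated intermediate 3 is the more acidic and less hindered site, so the second equivalent of 2 should enter on the other side of the ketone; the stereocentres form without control and are erased in step 2.

Step 2
Reactants: 4 dimethyl 2,4-bis(3-methylbut-2-enyl)-3-oxopentanedioate
Product: 5 2,10-dimethylundeca-2,9-dien-6-one (1,3-diprenylacetone)
Conditions: LiCl (3 equiv), H2O (4 equiv), DMSO, 150 °C
Reagents that add atoms: none
Why: Krapcho dealkoxycarbonylation, in which chloride demethylates each β-keto ester and the carboxylates lose CO2 under neutral conditions that should leave the trisubstituted alkenes untouched and remove both stereocentres.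

Step 3
Reactants: 6 dimethyl malonate (dimethyl propanedioate)
Product: 7 dimethyl 2-[bis(methylsulfanyl)methylidene]propanedioate
Conditions: K2CO3 (2.2 equiv), CS2 (1.1 equiv), DMF, rt; then MeI (2.2 equiv), 0 °C → rt
Reagents that add atoms: carbon disulfide, S=C=S; iodomethane, CI
Why: Standard ketene dithioacetal synthesis, in which the malonate carbanion adds to CS2, a second deprotonation gives the ene-1,1-dithiolate and both sulfur atoms are methylated by SN2, each by one equivalent of iodomethane.

Step 4
Reactants: 7 dimethyl 2-[bis(methylsulfanyl)methylidene]propanedioate
Product: 8 dimethyl 2-(dimethoxymethylidene)propanedioate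
Conditions: NaOMe (4 equiv), MeOH, reflux; cold aq NH4Cl
Reagents that add atoms: sodium methoxide, [Na+].[O-]C
Why: Twofold nucleophilic vinylic substitution (addition–elimination) at the electron-poor carbon of the push-pull alkene, in which the malonate-stabilised adduct expels the less basic methanethiolate and excess methoxide in methanol drives the exchange while making ester exchange degenerate.

Step 5
Reactants: 5 2,10-dimethylundeca-2,9-dien-6-one; 8 dimethyl 2-(dimethoxymethylidene)propanedioate
Product: 10 methyl 2,4-dihydroxy-6-methoxy-3,5-bis(3-methylbut-2-enyl)benzoate, via vinylic substitution adduct 9 (not isolated)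
Conditions: LiN(iPr)2 (1.1 equiv), THF, −78 °C; 8 (1.0 equiv), −78 → −20 °C; LiN(iPr)2 (2.5 equiv), −78 °C → rt; aq NH4Cl
Reagents that add atoms: none
Why: The lithium enolate of 5 adds to the acetal carbon of the push-pull alkene 8 and the malonate-stabilised carbanion expels one methoxide (addition–elimination, bond C5–C6); adduct 9 is at once deprotonated to a delocalised dienolate, which keeps the second methoxy group in place as the future C6–OMe. The second charge of LiN(iPr)2 removes an α′-proton, and the terminal carbon of this dianion attacks the ester that lies cis to the ketone arm (bond C2–C3), closing ring A by a 6-(enolendo)-exo-trig Dieckmann acylation; loss of methoxide and twofold enolisation then give the arene as its dilithium bis-phenoxide. The closest known reaction type is the base-mediated [3+3] condensation of ketone 1,3-dinucleophiles with alkoxymethylidene malonates to hydroxybenzoates, combined with the vinylic substitution of malonate ketene acetals and dithioacetals by ketone enolates. No stereocentre is created, and the one in 9 disappears on enolisation. The step needs acylation at carbon and not at the enolate oxygen (which would give a 2-pyranone); the higher nucleophilicity of the terminal carbon of the dianion, the low temperature kept until the second base charge and the irreversible aromatisation should secure this. Regiochemistry needs no control because both enolisable sides of 5 and both esters of 8 are equivalent, so only one benzoate can arise.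

Step 6
Reactants: 10 methyl 2,4-dihydroxy-6-methoxy-3,5-bis(3-methylbut-2-enyl)benzoate; 11 phenyllithium
Product: 12 [2,4-dihydroxy-6-methoxy-3,5-bis(3-methylbut-2-enyl)phenyl](phenyl)methanone
Conditions: 11 (5 equiv), THF, −78 °C → rt; aq NH4Cl
Reagents that add atoms: none
Why: Acyl substitution of a hindered ester by an aryllithium, in which two equivalents of 11 form the dilithium bis-phenoxide, a third adds to the ester, and the resulting ketone, flanked at both ortho positions (OLi and OMe) and conjugated to two phenoxide donors, should resist a second addition so that the reaction stops at the benzophenone.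

Compound list
1 | dimethyl 3-oxopentanedioate | COC(=O)CC(=O)CC(=O)OC | starting material
2 | prenyl bromide (1-bromo-3-methylbut-2-ene) | CC(C)=CCBr | starting material
3 | dimethyl 2-(3-methylbut-2-enyl)-3-oxopentanedioate (racemic; formed and consumed in the flask of step 1) | COC(=O)C(CC=C(C)C)C(=O)CC(=O)OC | intermediate
4 | dimethyl 2,4-bis(3-methylbut-2-enyl)-3-oxopentanedioate (mixture of diastereomers) | COC(=O)C(CC=C(C)C)C(=O)C(CC=C(C)C)C(=O)OC | intermediate
5 | 2,10-dimethylundeca-2,9-dien-6-one (1,3-diprenylacetone) | CC(C)=CCCC(=O)CCC=C(C)C | intermediate
6 | dimethyl malonate (dimethyl propanedioate) | COC(=O)CC(=O)OC | starting material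
7 | dimethyl 2-[bis(methylsulfanyl)methylidene]propanedioate | COC(=O)C(C(=O)OC)=C(SC)SC | intermediate
8 | dimethyl 2-(dimethoxymethylidene)propanedioate | COC(=O)C(C(=O)OC)=C(OC)OC | intermediate
9 | dimethyl 2-[1-methoxy-7-methyl-2-(3-methylbut-2-enyl)-3-oxooct-6-enylidene]propanedioate (racemic; present in the flask as its lithium dienolate) | COC(=O)C(C(=O)OC)=C(OC)C(CC=C(C)C)C(=O)CCC=C(C)C | intermediate
10 | methyl 2,4-dihydroxy-6-methoxy-3,5-bis(3-methylbut-2-enyl)benzoate | COC(=O)c1c(OC)c(CC=C(C)C)c(O)c(CC=C(C)C)c1O | intermediate
11 | phenyllithium | [Li]c1ccccc1 | starting material
12 | [2,4-dihydroxy-6-methoxy-3,5-bis(3-methylbut-2-enyl)phenyl](phenyl)methanone | COc1c(CC=C(C)C)c(O)c(CC=C(C)C)c(O)c1C(=O)c1ccccc1 | target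

Total step count: 6. Longest linear sequence: 4 steps (steps 1, 2, 5, 6 or steps 3, 4, 5, 6).

Steps most likely to fail

Step 5. Ring closure may run through the enolate oxygen (lactonisation) instead of carbon, or the α′-deprotonation of the delocalised monoanion may stay incomplete so that only the open adduct is recovered. The fallback sets out from 5 and 8 and comes back at 10, and it makes the oxygen closure a deliberate first stage. The enolate of 5 (LiN(iPr)2, 1.1 equiv, THF, −78 °C) is combined with 8 and the mixture is warmed to reflux, which should give methyl 4-methoxy-5-(3-methylbut-2-enyl)-6-(4-methylpent-3-enyl)-2-oxo-2H-pyran-3-carboxylate F1 as a stable, purifiable lactone. Heating F1 with Mg(OMe)2 in MeOH should reopen the lactone to the magnesium chelate of the keto diester. Oxygen closure is reversible under these conditions, while the Claisen-type carbon closure is made irreversible by aromatisation. This pyranone-to-phenol ring transformation under magnesium methoxide is a known reaction type and should deliver 10.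

Step 6. Addition may stall at the electron-rich bis-phenoxide ester, or a second addition may lead on to the triaryl carbinol. The fallback sets out from 10 and comes back at 12. Treatment of 10 with Me2AlN(OMe)Me (from AlMe3 and N,O-dimethylhydroxylamine hydrochloride, 4 equiv, toluene, 60 °C) should give 2,4-dihydroxy-N,6-dimethoxy-N-methyl-3,5-bis(3-methylbut-2-enyl)benzamide F2; aluminium bound to the ortho phenoxide activates the ester here instead of deactivating it. Excess PhMgBr in THF (0 °C → rt) should then add once, because the chelated tetrahedral intermediate of the Weinreb amide collapses only on work-up, giving 12.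

Step 4. The exchange may stop after the first sulfur has been replaced, since the mixed O,S-acetal is the weaker acceptor, or thiolate may demethylate the esters on prolonged heating. The fallback sets out from 6 and comes back at 8, bypassing 7. Dimethyl malonate 6 is condensed with tetramethyl orthocarbonate C(OMe)4 in Ac2O with catalytic ZnCl2 at 120–130 °C while methyl acetate distils off. This is the orthocarbonate counterpart of the orthoformate route to alkoxymethylidene malonates. No compound outside the list is made (F0).

Further compounds
F1 | step 5 | methyl 4-methoxy-5-(3-methylbut-2-enyl)-6-(4-methylpent-3-enyl)-2-oxo-2H-pyran-3-carboxylate | COC(=O)C1=C(OC)C(CC=C(C)C)=C(CCC=C(C)C)OC1=O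
F2 | step 6 | 2,4-dihydroxy-N,6-dimethoxy-N-methyl-3,5-bis(3-methylbut-2-enyl)benzamide | CON(C)C(=O)c1c(OC)c(CC=C(C)C)c(O)c(CC=C(C)C)c1O
F0 | step 4 | none | none
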